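The numbers in the tables are simulated from invented constants; scatter was added.

The pitfall with a climbing curve is to carry it forward as if the enzyme drawing it stayed the same. Here are the flasks, the earlier run and the questions.

all flasks: free enzyme 0.01 mol%
- oak: substrate 9.5 mM (fed, over 40 s); temperature 40 °C; run made earlier
- grey: substrate 19 mM; temperature 55 °C; everything together at the start; time 6.0 min
- violet: substrate 19 mM (fed, over 40 s); temperature 40 °C; time 6.0 min

- oak (time / s: target / %): 15.0: 1.7; 30.0: 5.2; 40.0: 7.3; 60.0: 15.0; 80.0: 19.9

(each reading ± 1 percentage point)

- the earlier runs do not show what temperature does; that part of a forecast is a guess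
- percentages count the whole charge, also what has not yet gone in
- no earlier run changes the charge of free enzyme; that part of a forecast is a guess

- which one finishes higher in amount of target, in percent of the substrate charged ("neither" within 2 percentage points) (grey / violet / neither)
- amount of target at the end, in percent of the substrate charged, grey
- amount of target at the end, in percent of the substrate charged, violet

Write the balance of free enzyme, the species charged in the smaller amount. A catalyst returns from each turn, so using the whole charge asks each enzyme molecule for one over the loading, 10000 turnovers: the turnover number demanded. The fraction of the charge used is then the turnovers delivered per enzyme divided by that demand.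

Oak gives a pace. From the end of its feed to its last reading, target rises 13 percentage points in 40.0 s, which read per enzyme charged is 31.5 /s, with the scatter of two readings in it. At that pace the demand takes 5.29 min, less than the 6.0 min of the run, with 0.710 min to spare. This reckoning of mine carries oak's pace over to violet, whose charge is twice oak's, and by it violet needs its enzyme at work through most of the run to use the whole charge. For grey it gives no number: oak shows nothing of temperature.

The forecast does give numbers: 72 % for grey (range 42 % to 95 %), 60 % for violet (range 40 % to 74 %), and grey ahead. On grey it warns: “However, free enzyme may denature at 55 °C, and all the substrate is present at once.”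

Grey ends at 13.2 % target and violet at 45.7 %, so violet finishes higher.

    free enzyme → unfolded enzyme (k = 0.0140 /min, Ea = 253 kJ/mol)
    substrate + free enzyme → target + free enzyme, rate k2*[substrate]*[free enzyme]/(1 + ([substrate]/Km2) + ([target]/Kp2)) (9.40 mM, 17.0 mM, k = 5.10 × 10⁵ /M/min, Ea = 13.0 kJ/mol)
    2 free enzyme → spent catalyst (k = 1.30 × 10⁵ /M/min, Ea = 35.0 kJ/mol)
    target ⇌ isomer of the product (K = 1.60, k = 0.0830 /min, Ea = 98.0 kJ/mol, ΔH = −42.0 kJ/mol)
    (constants at 40 °C)

In grey the making of target is half done by 0.444 min, far shorter than the run; free enzyme stands at 1.62 % of its charge at 3.00 min, and with 77 % of the substrate left at 6.00 min, target and isomer of the product together count 2310 turnovers per enzyme charged, a quarter of the demand. The neighbour flask like grey but with 0.004 mol% of free enzyme keeps 89 % of its substrate at the end, which counts 2840 turnovers per enzyme charged.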